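**Retrosynthetic overview**

- The target is two fully substituted 1,4-benzoquinones joined by an unbranched (CH2)13 tether. Ring A (2-OMe, 3-Me, 5-OH) carries the chain at C6, between the C5 hydroxyl and the C1 carbonyl; ring B (2,5-di-OH, 3-Me) carries it at its C6.
- In each ring the chain-bearing carbon is the one position that the parent methylquinone leaves as C–H. Both ring-C6–CH2 bonds are therefore cut to a quinone C–H plus a primary alkyl radical, and the thirteen methylenes become pentadecanedioic acid less its two carboxyl carbons.
- Both quinones come from one arene: 1,2,4,5-tetramethoxybenzene is C-methylated and oxidised to 2,5-dimethoxy-3-methyl-1,4-benzoquinone. Full hydrolysis gives the ring B partner; mono-hydrolysis at C5 gives the ring A partner and fixes the position of the single O-methyl before any chain is attached.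
- No ring is built. The half-ester of the diacid is attached to ring B by decarboxylative radical C–H alkylation, the ester is hydrolysed, and the freed carboxyl is used in the last step to attach ring A.
- The target has no stereocentres and no stereogenic double bonds.

Key step: step 9

Remark: ring A is the methoxy-hydroxy quinone and ring B the dihydroxy quinone; the carbonyl carbons are numbered C1 and C4, and the hydroxyquinones are drawn in the tautomeric form of the target SMILES.

**Route**

Step 1
Reactants: 1 1,2,4,5-tetramethoxybenzene
Product: 3 1,2,4,5-tetramethoxy-3-methylbenzene, via 2,3,5,6-tetramethoxyphenyllithium 2 (not isolated)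
Conditions: n-BuLi (1.1 equiv), TMEDA, THF, 0 °C to rt; then MeI, −78 °C to rt
Reagents that add atoms: iodomethane, CI
Why: Directed ortho-metalation removes the hydrogen flanked by two methoxy groups and the aryllithium is methylated by SN2 on iodomethane, one equivalent of base limiting the reaction to the mono-methyl arene.

Step 2
Reactants: 3 1,2,4,5-tetramethoxy-3-methylbenzene
Product: 4 2,5-dimethoxy-3-methyl-1,4-benzoquinone
Conditions: (NH4)2Ce(NO3)6 (2.5 equiv), MeCN/H2O, 0 °C
Reagents that add atoms: water, O
Why: Oxidative demethylation by tetravalent cerium, in which the arene radical cation is trapped by water at a para pair of methoxy-bearing carbons and two molecules of methanol are expelled, should give the 2,5-dimethoxy-para-quinone (both para pairs lead to the same compound).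

Step 3
Reactants: 4 2,5-dimethoxy-3-methyl-1,4-benzoquinone
Product: 5 2,5-dihydroxy-3-methyl-1,4-benzoquinone
Conditions: 2 M NaOH (aq, excess), dioxane, 80 °C; then 2 M HCl
Reagents that add atoms: sodium hydroxide, [Na+].[OH-]
Why: Double vinylogous ester saponification (conjugate addition–elimination of hydroxide at C2 and C5) under forcing conditions is the standard way to unmask 3-alkyl-2,5-dihydroxyquinones, the product being stable in the medium as its dianion and liberated by acid.

Step 4
Reactants: 4 2,5-dimethoxy-3-methyl-1,4-benzoquinone
Product: 6 5-hydroxy-2-methoxy-3-methyl-1,4-benzoquinone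
Conditions: NaOH (1.1 equiv, 0.1 M aq), THF, 0 °C; then 1 M HCl; chromatography
Reagents that add atoms: sodium hydroxide, [Na+].[OH-]
Why: Vinylogous ester saponification by addition–elimination under kinetic control should favour C5, whose enone partner C6 bears only hydrogen, over C2, whose partner C3 bears the methyl group and is a more hindered, alpha-substituted acceptor; the anion of the resulting hydroxyquinone resists a second substitution in the cold, and any 2-hydroxy-5-methoxy isomer would be removed by chromatography and the assignment checked by the NOE between O-methyl and C-methyl.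

Step 5
Reactants: 7 pentadecanedioic acid
Product: 8 dimethyl pentadecanedioate
Conditions: MeOH, H2SO4 (cat.), reflux
Reagents that add atoms: methanol, CO
Why: Fischer esterification is driven to the diester by the large excess of methanol.

Step 6
Reactants: 8 dimethyl pentadecanedioate
Product: 9 15-methoxy-15-oxopentadecanoic acid (pentadecanedioic acid monomethyl ester)
Conditions: KOH (1.0 equiv), MeOH/THF, rt; then 1 M HCl
Reagents that add atoms: potassium hydroxide, [K+].[OH-]
Why: Statistical half-saponification with one equivalent of hydroxide should give mainly the half-ester, which is separated from recovered diester (recycled) and diacid by acid–base extraction and crystallisation.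

Step 7
Reactants: 5 2,5-dihydroxy-3-methyl-1,4-benzoquinone (3 equiv); 9 15-methoxy-15-oxopentadecanoic acid
Product: 10 methyl 14-(2,5-dihydroxy-4-methyl-3,6-dioxocyclohexa-1,4-dien-1-yl)tetradecanoate
Conditions: AgNO3 (0.3 equiv), (NH4)2S2O8 (1.5 equiv, slow addition), MeCN/H2O (1:1), 65 °C
Reagents that add atoms: none
Why: In this silver-catalysed persulfate decarboxylative radical alkylation of a quinone (Jacobsen–Torssell, Minisci-type), divalent silver oxidises the free carboxyl of 9, loss of CO2 gives a nucleophilic primary radical that adds to the only unsubstituted ring carbon of 5 (as in the alkylation of 2-hydroxy-1,4-naphthoquinone and the peroxide alkylation of 2,5-dihydroxybenzoquinone), and the adduct radical is reoxidised to the quinone, while the methyl ester is inert and the excess of 5 suppresses radical dimerisation.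

Step 8
Reactants: 10 methyl 14-(2,5-dihydroxy-4-methyl-3,6-dioxocyclohexa-1,4-dien-1-yl)tetradecanoate
Product: 11 14-(2,5-dihydroxy-4-methyl-3,6-dioxocyclohexa-1,4-dien-1-yl)tetradecanoic acid
Conditions: NaOH (aq, 5 equiv), THF/MeOH, 40 °C, N2; then 1 M HCl
Reagents that add atoms: sodium hydroxide, [Na+].[OH-]
Why: This is an ordinary ester saponification in which ring B sits as its dianion, the form in which such dihydroxyquinones are generated in alkali, and returns unchanged on acidification, exclusion of air guarding against oxidative degradation.

Step 9
Reactants: 11 14-(2,5-dihydroxy-4-methyl-3,6-dioxocyclohexa-1,4-dien-1-yl)tetradecanoic acid; 6 5-hydroxy-2-methoxy-3-methyl-1,4-benzoquinone (3 equiv)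
Product: 12 2,5-dihydroxy-3-[13-(2-hydroxy-5-methoxy-4-methyl-3,6-dioxocyclohexa-1,4-dien-1-yl)tridecyl]-6-methyl-1,4-benzoquinone (target CNP0107579.0)
Conditions: AgNO3 (0.3 equiv), (NH4)2S2O8 (1.5 equiv, slow addition), MeCN/H2O (1:1), 65 °C
Reagents that add atoms: none
Why: Persulfate oxidises monovalent to divalent silver, which takes one electron from the carboxylate of 11; the acyloxy radical loses CO2 and the primary alkyl radical at the chain end adds to C6 of 6, the adduct radical then being oxidised and deprotonated back to the quinone, so the C6–CH2 bond that completes the thirteen-methylene tether is formed with no ring closed and no stereocentre created. The closest known reaction type is the Jacobsen–Torssell (Minisci-type) decarboxylative alkylation of quinones, established for hydroxyquinones such as 2-hydroxy-1,4-naphthoquinone, together with the classical peroxide alkylation of 2,5-dihydroxybenzoquinones. The step needs site selectivity, and the substrates secure it: 6 has a single ring C–H (C6, flanked by the C5 hydroxyl and the C1 carbonyl), while ring B of 11 is fully substituted and offers no position for addition. The position of the lone O-methyl (on C2, next to the C-methyl) was fixed in step 4, so no oxygen has to be differentiated after the union. Compound 6 is used in excess and the persulfate is added slowly to keep the radical concentration low, which should favour addition over dimerisation or further oxidation of the radical.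

**Compound list**

1 | 1,2,4,5-tetramethoxybenzene | COc1cc(OC)c(OC)cc1OC | starting material
2 | 2,3,5,6-tetramethoxyphenyllithium | COc1cc(OC)c(OC)c([Li])c1OC | intermediate
3 | 1,2,4,5-tetramethoxy-3-methylbenzene | COc1cc(OC)c(OC)c(C)c1OC | intermediate
4 | 2,5-dimethoxy-3-methyl-1,4-benzoquinone | COC1=CC(=O)C(OC)=C(C)C1=O | intermediate
5 | 2,5-dihydroxy-3-methyl-1,4-benzoquinone | OC1=CC(=O)C(O)=C(C)C1=O | intermediate
6 | 5-hydroxy-2-methoxy-3-methyl-1,4-benzoquinone | COC1=C(C)C(=O)C(O)=CC1=O | intermediate
7 | pentadecanedioic acid | OC(=O)CCCCCCCCCCCCCC(=O)O | starting material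
8 | dimethyl pentadecanedioate | COC(=O)CCCCCCCCCCCCCC(=O)OC | intermediate
9 | 15-methoxy-15-oxopentadecanoic acid | COC(=O)CCCCCCCCCCCCCC(=O)O | intermediate
10 | methyl 14-(2,5-dihydroxy-4-methyl-3,6-dioxocyclohexa-1,4-dien-1-yl)tetradecanoate | COC(=O)CCCCCCCCCCCCCC1=C(O)C(=O)C(C)=C(O)C1=O | intermediate
11 | 14-(2,5-dihydroxy-4-methyl-3,6-dioxocyclohexa-1,4-dien-1-yl)tetradecanoic acid | OC(=O)CCCCCCCCCCCCCC1=C(O)C(=O)C(C)=C(O)C1=O | intermediate
12 | 2,5-dihydroxy-3-[13-(2-hydroxy-5-methoxy-4-methyl-3,6-dioxocyclohexa-1,4-dien-1-yl)tridecyl]-6-methyl-1,4-benzoquinone | COC1=C(C)C(=O)C(O)=C(CCCCCCCCCCCCCC2=C(O)C(=O)C(C)=C(O)C2=O)C1=O | target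

**Step count**

Total: 9 steps. Longest linear sequence: 6 steps (steps 1, 2, 3, 7, 8, 9).

**Three steps most likely to fail**

1. Step 9 (key union). The dihydroxyquinone end of 11, or the product, may be degraded by divalent silver and persulfate or withdrawn from solution as a silver salt. The primary radical would then be lost to dimerisation, hydrogen abstraction or over-oxidation instead of adding to 6. The fallback is polar instead of radical and forms the same ring-carbon-to-CH2 bonds; it sets out from 5 and 6 and comes back at 12. Purchased tridecane-1,13-diol F1 is oxidised under Swern conditions ((COCl)2, DMSO, Et3N, CH2Cl2, −78 °C) to tridecanedial F2. F2, used in excess, is joined to 5 by an organocatalytic three-component reductive alkylation (L-proline cat., Hantzsch ester, CH2Cl2, rt): Knoevenagel condensation at the single ring C–H, then conjugate hydride transfer. This should give 13-(2,5-dihydroxy-4-methyl-3,6-dioxocyclohexa-1,4-dien-1-yl)tridecanal F3. The same reductive alkylation of 6 with F3 should give 12. In this variant both aldehyde carbons stay in the chain, so the tether comes from a thirteen-carbon dialdehyde and steps 5 to 8 are not needed.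

2. Step 7. The electron-rich quinone 5 may be over-oxidised, or the long-chain acid 9 may mix poorly with the aqueous oxidant, so that decarboxylation outruns addition and the chain ends up as alkane, alkene or dimer. The fallback uses a preformed radical source with no metal and no persulfate; it sets out from 9 and comes back at 10. Acid 9 is converted with (COCl)2 and catalytic DMF in CH2Cl2 into methyl 15-chloro-15-oxopentadecanoate F4. F4 is treated with Na2O2 in Et2O/H2O at 0 °C to give bis(15-methoxy-15-oxopentadecanoyl) peroxide F5. F5 is decomposed in AcOH at 90–95 °C in the presence of 5, the classical diacyl peroxide alkylation of 2,5-dihydroxybenzoquinones, the peroxide acting both as radical source and as oxidant for the adduct; this should give 10.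

3. Step 4. Hydroxide may attack both methoxy-bearing carbons with poor site selectivity, or hydrolysis may run on to 5. The fallback is a protect–methylate–deprotect sequence instead of a selective cleavage; it sets out from 5 and comes back at 6. Acid-catalysed etherification of 5 with benzyl alcohol (TsOH cat., toluene, 80 °C), which in 3-alkyl-2,5-dihydroxyquinones enters at the hydroxyl remote from the alkyl group, should give 5-(benzyloxy)-2-hydroxy-3-methyl-1,4-benzoquinone F6. O-Methylation of the remaining hydroxyl (MeI, Ag2O, CHCl3, rt) should give 5-(benzyloxy)-2-methoxy-3-methyl-1,4-benzoquinone F7. Hydrogenolysis (H2, 10% Pd/C, EtOAc) removes the benzyl group and reduces the ring to 5-methoxy-6-methylbenzene-1,2,4-triol F8, which is reoxidised by air on work-up to 6.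

**Further compounds**

F1 | step 9 | tridecane-1,13-diol | OCCCCCCCCCCCCCO
F2 | step 9 | tridecanedial | O=CCCCCCCCCCCCC=O
F3 | step 9 | 13-(2,5-dihydroxy-4-methyl-3,6-dioxocyclohexa-1,4-dien-1-yl)tridecanal | O=CCCCCCCCCCCCCC1=C(O)C(=O)C(C)=C(O)C1=O
F4 | step 7 | methyl 15-chloro-15-oxopentadecanoate | COC(=O)CCCCCCCCCCCCCC(=O)Cl
F5 | step 7 | bis(15-methoxy-15-oxopentadecanoyl) peroxide | COC(=O)CCCCCCCCCCCCCC(=O)OOC(=O)CCCCCCCCCCCCCC(=O)OC
F6 | step 4 | 5-(benzyloxy)-2-hydroxy-3-methyl-1,4-benzoquinone | OC1=C(C)C(=O)C(OCc2ccccc2)=CC1=O
F7 | step 4 | 5-(benzyloxy)-2-methoxy-3-methyl-1,4-benzoquinone | COC1=C(C)C(=O)C(OCc2ccccc2)=CC1=O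
F8 | step 4 | 5-methoxy-6-methylbenzene-1,2,4-triol | COc1c(C)c(O)c(O)cc1O
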